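**Retrosynthetic overview**
1. Target ⇒ two ester C–O bonds and a C1 ketone unmasked from a silyl enol ether ⇒ diol 22 ⇒ bridged 15,9-lactone 21, whose lactone C–O bond ties C6 to the 9R centre.
2. Seven-membered ring (formed last) ⇒ lactone-enolate aldol onto the C5 cyclobutanone of 17, then Barton–McCombie removal of the C5 oxygen.
3. C1 oxygen ⇒ C–H to C–O conversion on keto lactone 12, relayed from the C5 carbonyl (key step; iridium-catalysed silylation, then oxidation).
4. δ-Lactone (temporary ring, formed second) ⇒ reagent-controlled vinylogous Mukaiyama aldol of aldehyde 7 with tiglate dienolate 9.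
5. Cyclobutane and six-membered ring (formed first, together) ⇒ intramolecular ketene–alkene [2+2] of (R)-citronellic acid oxidised at its E-methyl.

Assumption: atoms carry longipinane-type labels (C1 ketone carbon; C2; C3 with methyl C12; cyclobutane C4, C5, C11, C10; C6 with methyl C13 and C15H2O; C7; C8; C9 with O; C14 methyl on C10), "syn/anti" refer to the C1–C3 bridge, and the given SMILES (3R, 9R) is the absolute configuration.

**Route**

Step 1
Reactants: 1 (R)-citronellic acid
Product: 2 (3R,6E)-8-hydroxy-3,7-dimethyloct-6-enoic acid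
Conditions: SeO2 (0.3 equiv), t-BuOOH (3 equiv), salicylic acid (0.1 equiv), CH2Cl2, 0 °C→rt
Reagents that add atoms: tert-butyl hydroperoxide CC(C)(C)OO; selenium dioxide O=[Se]=O
Why: Sharpless–Umbreit allylic oxidation (ene reaction then [2,3]-sigmatropic shift) oxidises only the E-methyl of the trisubstituted alkene, fixing the 6E geometry that later places C9 anti and C14 syn on the cyclobutane, while the C3 stereocentre is untouched.

Step 2
Reactants: 2 (3R,6E)-8-hydroxy-3,7-dimethyloct-6-enoic acid
Product: 3 (3R,6E)-3,7-dimethyl-8-(triethylsilyloxy)oct-6-enoic acid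
Conditions: Et3SiCl (2.3 equiv), imidazole (4.6 equiv), CH2Cl2, 0 °C→rt; then MeOH/H2O, rt
Reagents that add atoms: chlorotriethylsilane CC[Si](Cl)(CC)CC
Why: Standard bis-silylation followed by selective hydrolysis of the labile silyl ester leaves a primary triethylsilyl ether that survives ketene generation and is oxidised directly in step 4.

Step 3
Reactants: 3 (3R,6E)-3,7-dimethyl-8-(triethylsilyloxy)oct-6-enoic acid
Product: 6 2,7-dimethyl-7-[(triethylsilyloxy)methyl]bicyclo[3.1.1]heptan-6-one, via acid chloride 4 (not isolated), via ketene 5 (not isolated)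
Conditions: 1-chloro-N,N,2-trimethylprop-1-en-1-amine (1.2 equiv), CH2Cl2, 0 °C→rt; then slow addition (8 h) to Et3N (5 equiv), toluene, 110 °C, 0.005 M
Reagents that add atoms: none
Why: Snider-type intramolecular ketene–alkene [2+2] cycloaddition: the ketene carbonyl carbon (C5) bonds to the less substituted alkene carbon C11 and the tertiary centre C10 closes onto C4 to give the bicyclo[3.1.1]heptan-6-one; suprafacial addition turns the E-alkene into C14 syn/C9 anti, and C10 adds to the ketene face opposite the C3 methyl (no syn-pentane clash with C14), so C4, C10 and C11 follow from the citronellic stereocentre.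

Step 4
Reactants: 6 2,7-dimethyl-7-[(triethylsilyloxy)methyl]bicyclo[3.1.1]heptan-6-one
Product: 7 2,7-dimethyl-6-oxobicyclo[3.1.1]heptane-7-carbaldehyde
Conditions: (COCl)2 (3 equiv), DMSO (6 equiv), CH2Cl2, −78 °C then −40 °C; Et3N (10 equiv), −78→0 °C
Reagents that add atoms: none
Why: Swern oxidation converts a primary triethylsilyl ether directly into the aldehyde (activated DMSO cleaves the primary Si–O bond); C10 is quaternary and the cyclobutanone is flanked by bridgeheads, so nothing can epimerise.

Step 5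
Reactants: 8 methyl tiglate
Product: 9 tert-butyl[(1-methoxy-2-methylbuta-1,3-dien-1-yl)oxy]dimethylsilane
Conditions: LiN(iPr)2 (1.1 equiv), THF/DMPU, −78 °C; t-BuMe2SiCl, −78 °C→rt
Reagents that add atoms: tert-butylchlorodimethylsilane CC(C)(C)[Si](C)(C)Cl
Why: Kinetic γ-deprotonation of the enoate and O-silylation give the silyl dienol ether (vinylogous ketene acetal).

Step 6
Reactants: 7 2,7-dimethyl-6-oxobicyclo[3.1.1]heptane-7-carbaldehyde; 9 tert-butyl[(1-methoxy-2-methylbuta-1,3-dien-1-yl)oxy]dimethylsilane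
Product: 10 methyl (2E,5R)-5-(2,7-dimethyl-6-oxobicyclo[3.1.1]heptan-7-yl)-5-hydroxy-2-methylpent-2-enoate
Conditions: B-phenyl oxazaborolidinone from N-tosyl-L-tryptophan + PhBCl2 (1.0 equiv, made in situ), 9 (1.6 equiv), i-PrOH (1.2 equiv), EtCN, −78 °C
Reagents that add atoms: none
Why: Kalesse-type enantioselective vinylogous Mukaiyama aldol (γ-attack) installs C6–C8, C13 and C15 in one step; the aldehyde sits on a quaternary carbon whose two ring neighbours are nearly equivalent, so the substrate has no facial bias and the oxazaborolidinone alone sets C9 (Re-face attack gives 9R; L-series expected on the Corey model, the D-tryptophan reagent being the switch if the assay shows 9S), and the aldehyde reacts ahead of the hindered cyclobutanone.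

Step 7
Reactants: 10 methyl (2E,5R)-5-(2,7-dimethyl-6-oxobicyclo[3.1.1]heptan-7-yl)-5-hydroxy-2-methylpent-2-enoate
Product: 12 (6R)-6-(2,7-dimethyl-6-oxobicyclo[3.1.1]heptan-7-yl)-3-methyltetrahydro-2H-pyran-2-one (C6 epimers), via saturated hydroxy ester 11 (not isolated)
Conditions: H2 (1 atm), Pd/C (10% Pd on carbon), EtOAc, rt; filter; then camphorsulfonic acid (10 mol %), toluene, 80 °C
Reagents that add atoms: none
Why: Hydrogenation of the enoate (both C6 epimers are used, as C6 is re-formed from an enolate) and acid-catalysed lactonisation of the δ-hydroxy ester give the lactone C–O bond that later controls C6; C9 is retained.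

Step 8
Reactants: 12 (6R)-6-(2,7-dimethyl-6-oxobicyclo[3.1.1]heptan-7-yl)-3-methyltetrahydro-2H-pyran-2-one
Product: 15 1,5-dihydroxy lactone (C5–OH syn; C1–OH cis to it), via hydrosilyl ether 13 (not isolated), via oxasilolane 14 (not isolated)
Conditions: (a) [Ir(cod)OMe]2 (0.5 mol %), Et2SiH2 (1.5 equiv), THF, rt, then evacuate; (b) [Ir(cod)OMe]2 (2 mol %), 3,4,7,8-tetramethyl-1,10-phenanthroline (5 mol %), norbornene (1.2 equiv), THF, 120 °C; (c) 30% H2O2, KHCO3, THF/MeOH, 50 °C, acidic work-up
Reagents that add atoms: hydrogen peroxide OO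
Why: Proposed new method: ketone-relayed iridium-catalysed γ-methylene C–H silylation across the C5–C11 cyclobutane edge followed by Tamao–Fleming oxidation (net C1–H to C1–OH); hydrosilylation delivers hydride to the open face of the C5 carbonyl (anti to the C1–C3 bridge, the syn face lying inside the boat-shaped six-membered ring), so O–SiEt2H points at the bridge, where the iridium silyl intermediate reaches only the C1–H cis to it (five-membered cis-fused oxasilolane; the mirror-related C3 site offers a methyl that would need a six-membered silacycle, and its own C–H is tertiary and turned away), and H2O2 replaces Si by OH with retention; closest known reaction type is the Hartwig hydroxyl-directed iridium-catalysed silylation of secondary C–H bonds to 1,3-diols, not yet shown for cyclobutanone-derived silyl ethers reaching onto a neighbouring bridge of a bicyclo[3.1.1]heptane.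

Step 9
Reactants: 15 1,5-dihydroxy lactone
Product: 17 5-keto lactone with C1 as triisopropylsilyl enol ether (C1=C2), via diketo lactone 16 (not isolated)
Conditions: Dess–Martin periodinane (2.6 equiv), pyridine, CH2Cl2, 0 °C→rt; pentane, filter; then i-Pr3SiOTf (1.3 equiv), Et3N (3 equiv), CH2Cl2, −78→0 °C
Reagents that add atoms: triisopropylsilyl trifluoromethanesulfonate CC(C)[Si](C(C)C)(C(C)C)OS(=O)(=O)C(F)(F)F
Why: Dess–Martin oxidation of both carbinols gives a β-diketone that cannot enolise through bridgehead C11, so soft enolisation can go only toward C2, which masks C1 as a robust silyl enol ether, leaves the C5 ketone free, and removes the retro-aldol path of the later C5 alkoxide.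

Step 10
Reactants: 17 5-keto lactone silyl enol ether
Product: 20 S-methyl xanthate of the tricyclic C5-hydroxy 15,9-lactone, via lithium aldolate 18 (not isolated), via lithium xanthate 19 (not isolated)
Conditions: LiN(iPr)2 (1.15 equiv), THF, −78 °C; CS2 (5 equiv), −78→−20 °C; MeI (6 equiv), →0 °C
Reagents that add atoms: carbon disulfide S=C=S; iodomethane CI
Why: Intramolecular aldol addition of the lactone enolate to the strained, non-enolisable cyclobutanone closes the seven-membered ring and creates quaternary C6; because C15 is tied to O9 the enolate reaches C5 only with C15 cis to O9 (C13 on the other side) and only on the face anti to the C1–C3 bridge, so C6 and C5 follow from the 9R centre, and in-situ xanthate formation (Chugaev elimination impossible, β-hydrogens being on bridgeheads) stops retro-aldol.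

Step 11
Reactants: 20 S-methyl xanthate
Product: 21 1-(triisopropylsilyloxy)longipin-1-en-15,9-olide
Conditions: Bu3SnH (2 equiv), AIBN (0.2 equiv), toluene, 100 °C
Reagents that add atoms: none
Why: Barton–McCombie deoxygenation of the tertiary xanthate; the C5 radical can take hydrogen only on the face syn to the C1–C3 bridge because C6 is held on the other face by the seven-membered ring and the lactone, which sets C5.

Step 12
Reactants: 21 1-(triisopropylsilyloxy)longipin-1-en-15,9-olide
Product: 22 1-(triisopropylsilyloxy)longipin-1-ene-9,15-diol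
Conditions: LiAlH4 (2.5 equiv), THF, 0→50 °C; Fieser work-up
Reagents that add atoms: none
Why: Hydride reduction of the lactone gives the 9,15-diol; the silyl enol ether is inert to LiAlH4 and no stereocentre is touched.

Step 13
Reactants: 22 1-(triisopropylsilyloxy)longipin-1-ene-9,15-diol; 23 angelic anhydride
Product: 24 9,15-bis(angeloyloxy)-1-(triisopropylsilyloxy)longipin-1-ene
Conditions: LiN(SiMe3)2 (2.4 equiv), THF, −20 °C; 23 (3 equiv), −20→0 °C
Reagents that add atoms: none
Why: Acylation of the dilithium alkoxide with the anhydride at low temperature, without a nucleophilic amine catalyst, esterifies the hindered C9 alcohol and avoids Z-to-E isomerisation to tiglate.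

Step 14
Reactants: 24 9,15-bis(angeloyloxy)-1-(triisopropylsilyloxy)longipin-1-ene
Product: 25 CNP0276938.1
Conditions: HF·pyridine, THF, 0 °C
Reagents that add atoms: none
Why: Fluoride cleavage of the silyl enol ether with protonation at C2 (a CH2, no new stereocentre) unveils the C1 ketone without touching the angelates.

**Compound list**
1 | (R)-citronellic acid [(3R)-3,7-dimethyloct-6-enoic acid] | C[C@H](CCC=C(C)C)CC(=O)O | starting material
2 | (3R,6E)-8-hydroxy-3,7-dimethyloct-6-enoic acid | C[C@H](CC/C=C(\C)CO)CC(=O)O | intermediate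
3 | (3R,6E)-3,7-dimethyl-8-(triethylsilyloxy)oct-6-enoic acid | C[C@H](CC/C=C(\C)CO[Si](CC)(CC)CC)CC(=O)O | intermediate
4 | (3R,6E)-3,7-dimethyl-8-(triethylsilyloxy)oct-6-enoyl chloride | C[C@H](CC/C=C(\C)CO[Si](CC)(CC)CC)CC(=O)Cl | intermediate (not isolated)
5 | (3R,6E)-3,7-dimethyl-8-(triethylsilyloxy)octa-1,6-dien-1-one (ketene) | C[C@H](CC/C=C(\C)CO[Si](CC)(CC)CC)C=C=O | intermediate (not isolated)
6 | 2,7-dimethyl-7-[(triethylsilyloxy)methyl]bicyclo[3.1.1]heptan-6-one (C5 ketone; C12 methyl anti to C10; C14 syn; C9H2OSiEt3 anti) | CC[Si](CC)(CC)OC[C@]1(C)[C@@H]2C(=O)[C@H]1CC[C@H]2C | intermediate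
7 | 2,7-dimethyl-6-oxobicyclo[3.1.1]heptane-7-carbaldehyde (ring stereochemistry as 6) | O=C[C@]1(C)[C@@H]2C(=O)[C@H]1CC[C@H]2C | intermediate
8 | methyl tiglate [methyl (E)-2-methylbut-2-enoate] | C/C=C(\C)C(=O)OC | starting material
9 | tert-butyl[(1-methoxy-2-methylbuta-1,3-dien-1-yl)oxy]dimethylsilane | C=CC(C)=C(OC)O[Si](C)(C)C(C)(C)C | intermediate
10 | methyl (2E,5R)-5-(2,7-dimethyl-6-oxobicyclo[3.1.1]heptan-7-yl)-5-hydroxy-2-methylpent-2-enoate (9R) | COC(=O)/C(C)=C/C[C@@H](O)[C@]1(C)[C@@H]2C(=O)[C@H]1CC[C@H]2C | intermediate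
11 | methyl (5R)-5-(2,7-dimethyl-6-oxobicyclo[3.1.1]heptan-7-yl)-5-hydroxy-2-methylpentanoate (C6 epimers) | COC(=O)C(C)CC[C@@H](O)[C@]1(C)[C@@H]2C(=O)[C@H]1CC[C@H]2C | intermediate (not isolated)
12 | (6R)-6-(2,7-dimethyl-6-oxobicyclo[3.1.1]heptan-7-yl)-3-methyltetrahydro-2H-pyran-2-one (C6 epimers) | CC1CC[C@@H](OC1=O)[C@]2(C)[C@@H]3C(=O)[C@H]2CC[C@H]3C | intermediate
13 | diethyl(hydrido)silyl ether of the C5 alcohol (O–Si syn) | CC1CC[C@@H](OC1=O)[C@]2(C)[C@@H]3[C@@H](O[SiH](CC)CC)[C@H]2CC[C@H]3C | intermediate (not isolated)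
14 | cis-fused oxasilolane (O5–SiEt2–C1) | CC1CC[C@@H](OC1=O)[C@]2(C)[C@@H]3[C@@H](O4)[C@H]2[C@@H]([Si]4(CC)CC)C[C@H]3C | intermediate (not isolated)
15 | 1,5-dihydroxy lactone (C5–OH syn; C1–OH cis to it) | CC1CC[C@@H](OC1=O)[C@]2(C)[C@@H]3[C@@H](O)[C@H]2[C@@H](O)C[C@H]3C | intermediate
16 | 1,5-diketo lactone | CC1CC[C@@H](OC1=O)[C@]2(C)[C@@H]3C(=O)[C@H]2C(=O)C[C@H]3C | intermediate (not isolated)
17 | 5-keto lactone, C1 triisopropylsilyl enol ether | CC1CC[C@@H](OC1=O)[C@]2(C)[C@@H]3C(=O)[C@H]2C(O[Si](C(C)C)(C(C)C)C(C)C)=C[C@H]3C | intermediate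
18 | lithium aldolate (tricyclic; C5–OLi syn; C6 quaternary) | O=C4[C@@]1(C)CC[C@@H](O4)[C@]2(C)[C@@H]3[C@@]1([O-])[C@H]2C(O[Si](C(C)C)(C(C)C)C(C)C)=C[C@H]3C.[Li+] | intermediate (not isolated)
19 | lithium O-alkyl dithiocarbonate of 18 | O=C4[C@@]1(C)CC[C@@H](O4)[C@]2(C)[C@@H]3[C@@]1(OC(=S)[S-])[C@H]2C(O[Si](C(C)C)(C(C)C)C(C)C)=C[C@H]3C.[Li+] | intermediate (not isolated)
20 | S-methyl xanthate of the tricyclic C5-hydroxy 15,9-lactone | O=C4[C@@]1(C)CC[C@@H](O4)[C@]2(C)[C@@H]3[C@@]1(OC(=S)SC)[C@H]2C(O[Si](C(C)C)(C(C)C)C(C)C)=C[C@H]3C | intermediate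
21 | 1-(triisopropylsilyloxy)longipin-1-en-15,9-olide | O=C4[C@@]1(C)CC[C@@H](O4)[C@]2(C)[C@@H]3[C@H]1[C@H]2C(O[Si](C(C)C)(C(C)C)C(C)C)=C[C@H]3C | intermediate
22 | 1-(triisopropylsilyloxy)longipin-1-ene-9,15-diol | OC[C@@]1(C)CC[C@@H](O)[C@]2(C)[C@@H]3[C@H]1[C@H]2C(O[Si](C(C)C)(C(C)C)C(C)C)=C[C@H]3C | intermediate
23 | angelic anhydride [(Z)-2-methylbut-2-enoic anhydride] | C/C=C(/C)C(=O)OC(=O)/C(C)=C\C | starting material
24 | 9,15-bis(angeloyloxy)-1-(triisopropylsilyloxy)longipin-1-ene | C/C=C(/C)C(=O)OC[C@@]1(C)CC[C@@H](OC(=O)/C(C)=C\C)[C@]2(C)[C@@H]3[C@H]1[C@H]2C(O[Si](C(C)C)(C(C)C)C(C)C)=C[C@H]3C | intermediate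
25 | CNP0276938.1 [9,15-bis(angeloyloxy)longipinan-1-one in the labels used here] | C/C=C(/C)C(=O)OC[C@@]1(C)CC[C@@H](OC(=O)/C(C)=C\C)[C@]2(C)[C@@H]3[C@H]1[C@H]2C(=O)C[C@H]3C | target

**Totals**
Total steps: 14. Longest linear sequence: 13 steps (1 to 25 through steps 1–4 and 6–14; step 5 is a one-step side branch).

**Steps most likely to fail, with fallbacks**

Step 8 (the proposed new step). The risks are hydrosilylation on the wrong face and failure of iridium to enter the concave C1 site. The fallback uses known copper chemistry (Schönecker-type imine-directed β-hydroxylation of ketones, as practised on steroid ketones). It sets out from 12: condensation with pyridin-2-ylmethanamine (TsOH, toluene, molecular sieves) gives the 2-picolyl imine F1. Treatment with Cu(MeCN)4PF6, sodium ascorbate and O2 (acetone/MeOH, 50 °C), then aqueous Na4EDTA/AcOH hydrolysis, gives the 1-hydroxy-5-keto lactone F2. A single Dess–Martin oxidation converts F2 into diketone 16, which is silylated as in step 9, so the route is rejoined at 16 and hence 17.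

Step 10. The risks are a strained bridged transition state and retro-aldol before the alkoxide is trapped. The fallback sets out from 17: LiN(iPr)2 with Me3SiCl as internal quench (THF, −78 °C) gives the lactone trimethylsilyl ketene acetal F3. N-Bromosuccinimide (1.0 equiv, −78 °C; the O,O-ketene acetal reacts far faster than the hindered silyl enol ether) gives the α-bromo lactone F4. SmI2 (2.2 equiv, THF, −78 °C) then effects an intramolecular samarium Reformatsky cyclisation, whose chelated trivalent samarium aldolate does not revert, to give the tricyclic C5-hydroxy 15,9-lactone F5. NaH/CS2/MeI converts F5 into xanthate 20, where the route is rejoined.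

Step 3. The risks are dimerisation and the low reactivity of a simple alkylketene toward an alkene bearing an allylic silyl ether. The fallback sets out from 3: coupling with pyrrolidine (EDC·HCl, HOBt) gives the pyrrolidine amide F6. Tf2O and 2,4,6-collidine in refluxing 1,2-dichloroethane generate the keteniminium triflate F7, a stronger electrophile that undergoes the same crossed [2+2] (Ghosez-type) to give the cyclobutaniminium triflate F8. Aqueous NaHCO3 hydrolysis returns cyclobutanone 6.

**Further compounds**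
F1 | step 8 | 2-picolyl imine of keto lactone 12 (E/Z) | CC1CC[C@@H](OC1=O)[C@]2(C)[C@@H]3C(=NCc4ccccn4)[C@H]2CC[C@H]3C
F2 | step 8 | 1-hydroxy-5-keto lactone (C1–OH as in 15) | CC1CC[C@@H](OC1=O)[C@]2(C)[C@@H]3C(=O)[C@H]2[C@@H](O)C[C@H]3C
F3 | step 10 | lactone trimethylsilyl ketene acetal of 17 | CC1=C(O[Si](C)(C)C)O[C@H](CC1)[C@]2(C)[C@@H]3C(=O)[C@H]2C(O[Si](C(C)C)(C(C)C)C(C)C)=C[C@H]3C
F4 | step 10 | α-bromo lactone (C6 epimers) | CC1(Br)CC[C@@H](OC1=O)[C@]2(C)[C@@H]3C(=O)[C@H]2C(O[Si](C(C)C)(C(C)C)C(C)C)=C[C@H]3C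
F5 | step 10 | tricyclic C5-hydroxy 15,9-lactone | O=C4[C@@]1(C)CC[C@@H](O4)[C@]2(C)[C@@H]3[C@@]1(O)[C@H]2C(O[Si](C(C)C)(C(C)C)C(C)C)=C[C@H]3C
F6 | step 3 | pyrrolidine amide of 3 | C[C@H](CC/C=C(\C)CO[Si](CC)(CC)CC)CC(=O)N1CCCC1
F7 | step 3 | keteniminium triflate | C[C@H](CC/C=C(\C)CO[Si](CC)(CC)CC)C=C=[N+]1CCCC1.[O-]S(=O)(=O)C(F)(F)F
F8 | step 3 | cyclobutaniminium triflate | CC[Si](CC)(CC)OC[C@]1(C)[C@@H]2C(=[N+]3CCCC3)[C@H]1CC[C@H]2C.[O-]S(=O)(=O)C(F)(F)F
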